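**Strategy**

The synthesis rests on cutting ring A, fully substituted in the target, at C4a–C8a and tracing it to a squarate-derived cyclobutenone. In one thermal operation (Moore rearrangement, step 3) the four-membered ring opens to a dienylketene that electrocyclises, forging C4a–C8a and closing ring A as a phenol. The step exploits the para relationship between the C8a oxygen and the C6 methoxy and the need to distinguish the C5, C6, C7 and C8a oxygens: they emerge as ethyl ether, methyl ether, isopropyl ether and free hydroxyl, with C4a the only unsubstituted carbon. The precursor is a 2-methyl-3-isopropoxycyclobutenone whose sp3 carbon carries a methoxy and a 1-ethoxyvinyl group.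

Key step: step 3

Remark: atom labels (C2–C9, C4a, C8a; C9 = carbinol carbon) follow the chromanone numbering of the target and are used for all intermediates.
Remark: C2 (lactol) and C3 (alpha to the C4 ketone) can epimerise through the ring-opened keto aldehyde, so only C9 is set by a reagent; the (2S,3R) arrangement next to 9S is assumed to be the thermodynamically preferred one, reached by equilibration in steps 11 and 12.
Remark: the C5 and C8a oxygens are never both free before ring C is closed: C8a–O is acylated (step 5) before the C5 ether is cleaved (step 6), and C5–O is silylated (step 7) before C8a–O is released (step 8).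

**Route**

Step 1
Reactants: 1 diisopropyl squarate
Product: 3 3-isopropoxy-4-methylcyclobut-3-ene-1,2-dione, via hydroxy adduct 2 (not isolated)
Conditions: MeLi, THF, −78 °C; then 12 M HCl, CH2Cl2, 20 °C
Reagents that add atoms: methyllithium, [Li]C
Why: Organolithium 1,2-addition to one squarate carbonyl followed by acid-induced collapse of the hydroxy adduct with loss of propan-2-ol (vinylogous hemiketal hydrolysis) is the standard entry to 3-alkoxy-4-alkylcyclobutenediones.

Step 2
Reactants: 3 3-isopropoxy-4-methylcyclobut-3-ene-1,2-dione; 4 ethyl vinyl ether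
Product: 7 4-(1-ethoxyvinyl)-3-isopropoxy-4-methoxy-2-methylcyclobut-2-en-1-one (racemic), via 1-ethoxyvinyllithium 5 (not isolated), via lithium alkoxide 6 (not isolated)
Conditions: 4, t-BuLi, THF, −78 → 0 °C; then 3, −78 °C; then MeOTf, −78 → 0 °C
Reagents that add atoms: methyl trifluoromethanesulfonate, COS(=O)(=O)C(F)(F)F
Why: The alpha-lithiated vinyl ether adds 1,2 to the carbonyl next to the isopropoxy-bearing carbon, which is the more electrophilic one because the other carbonyl is a vinylogous ester, and the tertiary lithium alkoxide is then O-methylated in the flask (Williamson-type alkylation with a triflate); the new quaternary centre is racemic and disappears in step 3.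

Step 3
Reactants: 7 4-(1-ethoxyvinyl)-3-isopropoxy-4-methoxy-2-methylcyclobut-2-en-1-one
Product: 10 5-ethoxy-3-isopropoxy-4-methoxy-2-methylphenol, via dienylketene 8 (not isolated), via cyclohexadienone 9 (not isolated)
Conditions: toluene (degassed, dilute), 110 °C
Reagents that add atoms: none
Why: Thermal conrotatory 4π electrocyclic opening of the bond between the carbonyl carbon and the sp3 carbon gives the dienylketene, whose ketene carbon (future C8a) and vinyl CH2 (future C4a) join in a thermal disrotatory 6π electrocyclisation; tautomerisation of the cyclohexa-2,4-dienone then gives the phenol. This is the Moore rearrangement of 4-alkenyl-4-alkoxycyclobutenones, an established benzannulation. Ring A is closed by the 6π electrocyclisation (C4a–C8a bond), and no stereocentre is created because the racemic quaternary carbon becomes the sp2 carbon C6. The step needs torquoselective opening with the ethoxyvinyl group turning inward; the donor methoxy group on the breaking bond prefers outward rotation, and an unproductive ketene isomer can reclose and reopen. The substitution pattern is already fixed by the regiochemistry of step 2, so the ketene oxygen can only appear as the free C8a hydroxyl para to the C6 methoxy, flanked by the C8 methyl and the unsubstituted C4a.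

Step 4
Reactants: 10 5-ethoxy-3-isopropoxy-4-methoxy-2-methylphenol
Product: 12 1-(6-ethoxy-2-hydroxy-4-isopropoxy-5-methoxy-3-methylphenyl)ethan-1-one, via aryl acetate 11 (not isolated)
Conditions: Ac2O, BF3·OEt2 (promoter), 0 → 50 °C; then NaOAc (aq), MeOH, 50 °C
Reagents that add atoms: acetic anhydride, CC(=O)OC(C)=O
Why: O-Acetylation and Lewis-acid Fries rearrangement deliver the acetyl group to C4a, the only unsubstituted ring carbon and ortho to the hydroxyl, and the product is held as a boron chelate that is hydrolysed on work-up, while the ethyl, methyl and isopropyl ethers tolerate BF3.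

Step 5
Reactants: 12 1-(6-ethoxy-2-hydroxy-4-isopropoxy-5-methoxy-3-methylphenyl)ethan-1-one; 13 4-isopropoxybenzoic acid
Product: 15 2-acetyl-3-ethoxy-5-isopropoxy-4-methoxy-6-methylphenyl 4-isopropoxybenzoate, via acid chloride 14 (not isolated)
Conditions: 13, (COCl)2, DMF (cat.), CH2Cl2, 0 → 20 °C, evaporate; then 12, Et3N, DMAP (cat.), CH2Cl2, 0 → 20 °C
Reagents that add atoms: none
Why: Acylation of the hydrogen-bonded C8a phenol by the acid chloride under nucleophilic catalysis (esterification, first half of a Baker–Venkataraman sequence) masks C8a–O before the C5 oxygen is uncovered, so that the two oxygens ortho to the ketone never stand free together.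

Step 6
Reactants: 15 2-acetyl-3-ethoxy-5-isopropoxy-4-methoxy-6-methylphenyl 4-isopropoxybenzoate
Product: 16 2-acetyl-3,5-dihydroxy-4-methoxy-6-methylphenyl 4-hydroxybenzoate
Conditions: BCl3 (excess), CH2Cl2, −78 → 0 °C; then H2O, 0 °C
Reagents that add atoms: none
Why: Lewis-acid ether cleavage with BCl3 removes the two secondary isopropyl groups at low temperature and the C5 ethyl group through chelation with the ortho acetyl carbonyl, whereas the C6 methyl ether, neither secondary nor ortho to a carbonyl, and the aryl ester react more slowly.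

Step 7
Reactants: 16 2-acetyl-3,5-dihydroxy-4-methoxy-6-methylphenyl 4-hydroxybenzoate
Product: 17 2-acetyl-4-methoxy-6-methyl-3,5-bis(triisopropylsilyloxy)phenyl 4-(triisopropylsilyloxy)benzoate
Conditions: i-Pr3SiOTf, 2,6-lutidine, CH2Cl2, 0 → 20 °C
Reagents that add atoms: triisopropylsilyl trifluoromethanesulfonate, CC(C)[Si](OS(=O)(=O)C(F)(F)F)(C(C)C)C(C)C
Why: Silylation with a silyl triflate and a hindered pyridine base is forceful enough for the hindered, hydrogen-bonded C5 hydroxyl and does not attack the aryl ester; the triisopropylsilyl ethers resist the bases of steps 8 and 11 and leave with fluoride.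

Step 8
Reactants: 17 2-acetyl-4-methoxy-6-methyl-3,5-bis(triisopropylsilyloxy)phenyl 4-(triisopropylsilyloxy)benzoate
Product: 18 1-[2-hydroxy-5-methoxy-3-methyl-4,6-bis(triisopropylsilyloxy)phenyl]-3-[4-(triisopropylsilyloxy)phenyl]propane-1,3-dione
Conditions: LiN(SiMe3)2 (2.5 equiv), THF, −78 → −20 °C; then AcOH
Reagents that add atoms: none
Why: Baker–Venkataraman rearrangement: the methyl ketone enolate attacks the neighbouring aryl ester through a six-membered transition state, moving the aroyl group to carbon (C3–C9 bond) and releasing C8a–O as the only free phenol.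

Step 9
Reactants: 18 1-[2-hydroxy-5-methoxy-3-methyl-4,6-bis(triisopropylsilyloxy)phenyl]-3-[4-(triisopropylsilyloxy)phenyl]propane-1,3-dione
Product: 19 (3S)-3-hydroxy-1-[2-hydroxy-5-methoxy-3-methyl-4,6-bis(triisopropylsilyloxy)phenyl]-3-[4-(triisopropylsilyloxy)phenyl]propan-1-one
Conditions: RuCl[(S,S)-TsDPEN](p-cymene) (2 mol %), HCO2H/Et3N (1:1), CH2Cl2, 25 °C
Reagents that add atoms: none
Why: Noyori-type asymmetric transfer hydrogenation should reduce the unhindered aryl ketone at C9 and not the C4 carbonyl, which is flanked by two ortho substituents and hydrogen-bonded to C8a–OH, and the (S,S)-ligand delivers hydride in the outer-sphere transition state organised by the arene–aryl CH/π contact to the face that gives the 9S alcohol, as with acetophenone-type ketones.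

Step 10
Reactants: 19 (3S)-3-hydroxy-1-[2-hydroxy-5-methoxy-3-methyl-4,6-bis(triisopropylsilyloxy)phenyl]-3-[4-(triisopropylsilyloxy)phenyl]propan-1-one
Product: 20 (3S)-1-[2-hydroxy-5-methoxy-3-methyl-4,6-bis(triisopropylsilyloxy)phenyl]-3-(triethylsilyloxy)-3-[4-(triisopropylsilyloxy)phenyl]propan-1-one
Conditions: Et3SiCl, imidazole, CH2Cl2, −20 → 0 °C
Reagents that add atoms: chlorotriethylsilane, CC[Si](Cl)(CC)CC
Why: Chemoselective silylation of the secondary benzylic alcohol, the chelated and ortho-substituted C8a phenol being far less reactive, blocks C9–O for the enolate chemistry of step 11 without touching the stereocentre.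

Step 11
Reactants: 20 (3S)-1-[2-hydroxy-5-methoxy-3-methyl-4,6-bis(triisopropylsilyloxy)phenyl]-3-(triethylsilyloxy)-3-[4-(triisopropylsilyloxy)phenyl]propan-1-one
Product: 22 (2S,3R)-2-hydroxy-6-methoxy-8-methyl-3-{(S)-(triethylsilyloxy)[4-(triisopropylsilyloxy)phenyl]methyl}-5,7-bis(triisopropylsilyloxy)chroman-4-one, via formyl ketone 21 (not isolated)
Conditions: LiN(SiMe3)2 (2.3 equiv), THF, −78 °C; then HCO2CH2CF3, −78 °C; then AcOH, −78 → 0 °C
Reagents that add atoms: 2,2,2-trifluoroethyl formate, O=COCC(F)(F)F
Why: Crossed Claisen formylation of the kinetically generated phenoxide–enolate dianion at C3 with the activated formate gives the keto aldehyde, to which the C8a hydroxyl (the only free phenol, C5–O being silylated) adds to close ring C as the lactol; C3 and C2 are not set by the reagent and should settle by epimerisation through the open keto aldehyde into the (2S,3R) arrangement assumed to be favoured next to 9S.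

Step 12
Reactants: 22 (2S,3R)-2-hydroxy-6-methoxy-8-methyl-3-{(S)-(triethylsilyloxy)[4-(triisopropylsilyloxy)phenyl]methyl}-5,7-bis(triisopropylsilyloxy)chroman-4-one
Product: 23 (2S,3R)-2,5,7-trihydroxy-3-[(S)-hydroxy(4-hydroxyphenyl)methyl]-6-methoxy-8-methylchroman-4-one
Conditions: Bu4NF, AcOH (1:1), THF, 0 → 20 °C
Reagents that add atoms: none
Why: Fluoride-induced desilylation buffered with acetic acid removes the three aryl silyl ethers and the triethylsilyl ether near neutrality, which avoids acid-promoted dehydration to the chromone and base-promoted retro-aldol cleavage or lactol reopening, and leaves C9 untouched.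

**Compound list**

1 | diisopropyl squarate | CC(C)OC1=C(OC(C)C)C(=O)C1=O | starting material
2 | 4-hydroxy-2,3-diisopropoxy-4-methylcyclobut-2-en-1-one (racemic) | CC(C)OC1=C(OC(C)C)C(C)(O)C1=O | intermediate
3 | 3-isopropoxy-4-methylcyclobut-3-ene-1,2-dione | CC1=C(OC(C)C)C(=O)C1=O | intermediate
4 | ethyl vinyl ether | CCOC=C | starting material
5 | 1-ethoxyvinyllithium | [Li]C(=C)OCC | intermediate
6 | lithium 1-(1-ethoxyvinyl)-2-isopropoxy-3-methyl-4-oxocyclobut-2-en-1-olate (racemic) | [Li]OC1(C(=C)OCC)C(OC(C)C)=C(C)C1=O | intermediate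
7 | 4-(1-ethoxyvinyl)-3-isopropoxy-4-methoxy-2-methylcyclobut-2-en-1-one (racemic) | CCOC(=C)C1(OC)C(OC(C)C)=C(C)C1=O | intermediate
8 | (3Z)-5-ethoxy-3-isopropoxy-4-methoxy-2-methylhexa-1,3,5-trien-1-one | C=C(OCC)/C(OC)=C(\C(C)=C=O)OC(C)C | intermediate
9 | 5-ethoxy-3-isopropoxy-4-methoxy-2-methylcyclohexa-2,4-dien-1-one | O=C1CC(OCC)=C(OC)C(OC(C)C)=C1C | intermediate
10 | 5-ethoxy-3-isopropoxy-4-methoxy-2-methylphenol | CCOc1cc(O)c(C)c(OC(C)C)c1OC | intermediate
11 | 5-ethoxy-3-isopropoxy-4-methoxy-2-methylphenyl acetate | CCOc1cc(OC(C)=O)c(C)c(OC(C)C)c1OC | intermediate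
12 | 1-(6-ethoxy-2-hydroxy-4-isopropoxy-5-methoxy-3-methylphenyl)ethan-1-one | CC(=O)c1c(O)c(C)c(OC(C)C)c(OC)c1OCC | intermediate
13 | 4-isopropoxybenzoic acid | CC(C)Oc1ccc(cc1)C(O)=O | starting material
14 | 4-isopropoxybenzoyl chloride | CC(C)Oc1ccc(cc1)C(Cl)=O | intermediate
15 | 2-acetyl-3-ethoxy-5-isopropoxy-4-methoxy-6-methylphenyl 4-isopropoxybenzoate | CC(=O)c1c(OC(=O)c2ccc(OC(C)C)cc2)c(C)c(OC(C)C)c(OC)c1OCC | intermediate
16 | 2-acetyl-3,5-dihydroxy-4-methoxy-6-methylphenyl 4-hydroxybenzoate | CC(=O)c1c(OC(=O)c2ccc(O)cc2)c(C)c(O)c(OC)c1O | intermediate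
17 | 2-acetyl-4-methoxy-6-methyl-3,5-bis(triisopropylsilyloxy)phenyl 4-(triisopropylsilyloxy)benzoate | CC(=O)c1c(OC(=O)c2ccc(O[Si](C(C)C)(C(C)C)C(C)C)cc2)c(C)c(O[Si](C(C)C)(C(C)C)C(C)C)c(OC)c1O[Si](C(C)C)(C(C)C)C(C)C | intermediate
18 | 1-[2-hydroxy-5-methoxy-3-methyl-4,6-bis(triisopropylsilyloxy)phenyl]-3-[4-(triisopropylsilyloxy)phenyl]propane-1,3-dione | COc1c(O[Si](C(C)C)(C(C)C)C(C)C)c(C)c(O)c(C(=O)CC(=O)c2ccc(O[Si](C(C)C)(C(C)C)C(C)C)cc2)c1O[Si](C(C)C)(C(C)C)C(C)C | intermediate
19 | (3S)-3-hydroxy-1-[2-hydroxy-5-methoxy-3-methyl-4,6-bis(triisopropylsilyloxy)phenyl]-3-[4-(triisopropylsilyloxy)phenyl]propan-1-one | COc1c(O[Si](C(C)C)(C(C)C)C(C)C)c(C)c(O)c(C(=O)C[C@H](O)c2ccc(O[Si](C(C)C)(C(C)C)C(C)C)cc2)c1O[Si](C(C)C)(C(C)C)C(C)C | intermediate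
20 | (3S)-1-[2-hydroxy-5-methoxy-3-methyl-4,6-bis(triisopropylsilyloxy)phenyl]-3-(triethylsilyloxy)-3-[4-(triisopropylsilyloxy)phenyl]propan-1-one | COc1c(O[Si](C(C)C)(C(C)C)C(C)C)c(C)c(O)c(C(=O)C[C@H](O[Si](CC)(CC)CC)c2ccc(O[Si](C(C)C)(C(C)C)C(C)C)cc2)c1O[Si](C(C)C)(C(C)C)C(C)C | intermediate
21 | (3S)-2-[2-hydroxy-5-methoxy-3-methyl-4,6-bis(triisopropylsilyloxy)benzoyl]-3-(triethylsilyloxy)-3-[4-(triisopropylsilyloxy)phenyl]propanal (both epimers at the formyl-bearing carbon) | COc1c(O[Si](C(C)C)(C(C)C)C(C)C)c(C)c(O)c(C(=O)C(C=O)[C@H](O[Si](CC)(CC)CC)c2ccc(O[Si](C(C)C)(C(C)C)C(C)C)cc2)c1O[Si](C(C)C)(C(C)C)C(C)C | intermediate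
22 | (2S,3R)-2-hydroxy-6-methoxy-8-methyl-3-{(S)-(triethylsilyloxy)[4-(triisopropylsilyloxy)phenyl]methyl}-5,7-bis(triisopropylsilyloxy)chroman-4-one | COc1c(O[Si](C(C)C)(C(C)C)C(C)C)c(C)c2c(c1O[Si](C(C)C)(C(C)C)C(C)C)C(=O)[C@H]([C@H](O[Si](CC)(CC)CC)c1ccc(O[Si](C(C)C)(C(C)C)C(C)C)cc1)[C@@H](O)O2 | intermediate
23 | (2S,3R)-2,5,7-trihydroxy-3-[(S)-hydroxy(4-hydroxyphenyl)methyl]-6-methoxy-8-methylchroman-4-one | COc1c(O)c(C)c2c(c1O)C(=O)[C@H]([C@H](O)c1ccc(O)cc1)[C@@H](O)O2 | target

**Step count**

Total: 12 steps. Longest linear sequence: 12 steps (steps 1–12 from diisopropyl squarate; ethyl vinyl ether and 4-isopropoxybenzoic acid enter without prior steps).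

**Steps most likely to fail**

Step 11 (formylation and lactol closure). The enolate may expel the C9 silyloxy group (E1cB) to a chalcone that cyclises to a flavanone. The formate may also be consumed by O-acylation, or the C5 silyl group may shift to the enolate oxygen before C-acylation occurs. Fallback: starting from 20, the C8a phenol is O-formylated with formic acetic anhydride and pyridine at 0 °C to give the aryl formate F1. One equivalent of LiN(SiMe3)2 at −78 °C should then trigger an intramolecular O-to-C formyl transfer of the Baker–Venkataraman type. The enolate is intercepted as it forms, and the tetrahedral intermediate is already the lactol alkoxide. Protonation with AcOH returns to 22.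

Step 9 (transfer hydrogenation). The enolised diketone is in equilibrium with its cyclic hemiketal and may turn over slowly or cyclodehydrate to a flavone. The electron-rich benzylic alcohol may also ionise in the formate medium, which would erode enantiopurity or close a flavanone. Fallback: starting from 17, aminolysis of the aryl ester with propylamine in THF gives the acetophenone F2; this is now safe because C5–O is silylated. Me3SiOTf and Et3N convert it into the bis(trimethylsilyl) enol ether F3. F3 then undergoes a catalytic asymmetric Mukaiyama aldol addition to 4-(triisopropylsilyloxy)benzaldehyde F4, which is made from 4-hydroxybenzaldehyde with i-Pr3SiCl and imidazole. The aldol uses SiCl4 and a catalytic chiral binaphthyldiamine-derived bisphosphoramide (the enantiomer leading to 9S) in CH2Cl2 at −78 °C. Aqueous work-up returns to 19.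

Step 6 (BCl3 dealkylation). The slow, chelation-dependent cleavage of the C5 ethyl ether may be overtaken by demethylation at C6 once boron is bound to the C5 oxygen, or by attack on the aryl ester. Fallback: starting from 3, isopropyl vinyl ether is lithiated to 1-isopropoxyvinyllithium F5 and carried through the chemistry of steps 2 to 5. This gives the cyclobutenone F6, the phenol F7, the acetophenone F8 (acetylation kept at 20 °C to spare the C5 isopropyl ether) and the ester F9. All three ethers of F9 are secondary and should fall to BCl3 at −78 °C without recourse to chelation, returning to 16.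

**Further compounds**

F1 | step 11 | 4-methoxy-6-methyl-2-{(3S)-3-(triethylsilyloxy)-3-[4-(triisopropylsilyloxy)phenyl]propanoyl}-3,5-bis(triisopropylsilyloxy)phenyl formate | COc1c(O[Si](C(C)C)(C(C)C)C(C)C)c(C)c(OC=O)c(C(=O)C[C@H](O[Si](CC)(CC)CC)c2ccc(O[Si](C(C)C)(C(C)C)C(C)C)cc2)c1O[Si](C(C)C)(C(C)C)C(C)C
F2 | step 9 | 1-[2-hydroxy-5-methoxy-3-methyl-4,6-bis(triisopropylsilyloxy)phenyl]ethan-1-one | CC(=O)c1c(O)c(C)c(O[Si](C(C)C)(C(C)C)C(C)C)c(OC)c1O[Si](C(C)C)(C(C)C)C(C)C
F3 | step 9 | trimethyl({1-[5-methoxy-3-methyl-4,6-bis(triisopropylsilyloxy)-2-(trimethylsilyloxy)phenyl]ethenyl}oxy)silane | COc1c(O[Si](C(C)C)(C(C)C)C(C)C)c(C)c(O[Si](C)(C)C)c(C(=C)O[Si](C)(C)C)c1O[Si](C(C)C)(C(C)C)C(C)C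
F4 | step 9 | 4-(triisopropylsilyloxy)benzaldehyde | O=Cc1ccc(O[Si](C(C)C)(C(C)C)C(C)C)cc1
F5 | step 6 | 1-isopropoxyvinyllithium | [Li]C(=C)OC(C)C
F6 | step 6 | 4-(1-isopropoxyvinyl)-3-isopropoxy-4-methoxy-2-methylcyclobut-2-en-1-one (racemic) | C=C(OC(C)C)C1(OC)C(OC(C)C)=C(C)C1=O
F7 | step 6 | 3,5-diisopropoxy-4-methoxy-2-methylphenol | COc1c(OC(C)C)cc(O)c(C)c1OC(C)C
F8 | step 6 | 1-(2-hydroxy-4,6-diisopropoxy-5-methoxy-3-methylphenyl)ethan-1-one | CC(=O)c1c(O)c(C)c(OC(C)C)c(OC)c1OC(C)C
F9 | step 6 | 2-acetyl-3,5-diisopropoxy-4-methoxy-6-methylphenyl 4-isopropoxybenzoate | CC(=O)c1c(OC(=O)c2ccc(OC(C)C)cc2)c(C)c(OC(C)C)c(OC)c1OC(C)C
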